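## Retrosynthetic overview

1. Target ⇐ fluoride cleavage of a 2-(trimethylsilyl)ethyl (TMSE) ester, preceded by late angeloylation of the C3 hydroxyl, so the Z-ester never meets ozone or amines.
2. Ring B ⇐ intramolecular aldol cyclodehydration (C7 onto the C6 aldehyde) of a C8-keto/C6-aldehyde, both carbonyls unmasked in one ozonolysis.
3. Key union: the C9–C10 bond, by carbonyl allylation of the ring A ketone with a 2-substituted allylzinc (fragment B, already carrying C11); this sets C10.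
4. Ring A ketone ⇐ 4-methoxy-3-methylphenol: dearomatisation, CBS reduction (C3), hydroxyl-directed cyclopropanation (C4), reductive cyclopropane opening with enolate allylation (C5).
5. Fragment B ⇐ Evans alkylation (C11). Ring order: ring A first (from the arene), ring B last.

Assumption: the target is read as (3S,4R,5R,10S,11R)-3-angeloyloxy-10-hydroxy-8-oxoeremophil-6-en-12-oic acid (3-O, 4-Me, 5-Me and 10-OH all cis, called β); eremophilane numbering C1–C13 is used for locants, and the four starting materials 1, 11, 14 and 26 are taken as purchasable.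

## Route

**Fragment A (ring A ketone)**

Step 1
Reactants: 1 4-methoxy-3-methylphenol
Product: 2 4,4-dimethoxy-3-methylcyclohexa-2,5-dien-1-one
Conditions: PhI(OAc)2, MeOH, 0 °C
Reagents that add atoms: methanol, CO
Why: Oxidative dearomatisation of a para-alkoxyphenol with hypervalent iodine, the phenoxenium ion being trapped by methanol to give the quinone monoketal.

Step 2
Reactants: 2 4,4-dimethoxy-3-methylcyclohexa-2,5-dien-1-one
Product: 3 4,4-dimethoxy-3-methylcyclohex-2-en-1-one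
Conditions: H2 (1 atm), RhCl(PPh3)3 (5 mol%), benzene, rt
Reagents that add atoms: none
Why: Chemoselective homogeneous hydrogenation, in which RhCl(PPh3)3 saturates the disubstituted C=C of a cross-conjugated dienone and leaves the trisubstituted, methyl-bearing one.

Step 3
Reactants: 3 4,4-dimethoxy-3-methylcyclohex-2-en-1-one
Product: 4 (1S)-4,4-dimethoxy-3-methylcyclohex-2-en-1-ol
Conditions: (R)-2-methyl-CBS-oxazaborolidine (0.2 equiv), catecholborane, toluene, −78 °C; aq. NaOH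
Reagents that add atoms: none
Why: Corey–Bakshi–Shibata reduction in which the alkenyl arm acts as the large group, so the (R)-catalyst gives the (S)-allylic alcohol and sets C3.

Step 4
Reactants: 4 (1S)-4,4-dimethoxy-3-methylcyclohex-2-en-1-ol
Product: 5 (1R,2S,6S)-5,5-dimethoxy-6-methylbicyclo[4.1.0]heptan-2-ol
Conditions: Et2Zn (3 equiv), CH2I2 (3 equiv), CH2Cl2, 0 °C → rt; aq. NH4Cl
Reagents that add atoms: diiodomethane, ICI
Why: Hydroxyl-directed Simmons–Smith (Furukawa) cyclopropanation delivers CH2 syn to the zinc alkoxide, which fixes the future C4 methyl cis to the C3 oxygen.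

Step 5
Reactants: 5 (1R,2S,6S)-5,5-dimethoxy-6-methylbicyclo[4.1.0]heptan-2-ol
Product: 6 tert-butyl{[(1R,2S,6S)-5,5-dimethoxy-6-methylbicyclo[4.1.0]heptan-2-yl]oxy}dimethylsilane
Conditions: TBSCl, imidazole, DMF, rt
Reagents that add atoms: tert-butyldimethylsilyl chloride, CC(C)(C)[Si](C)(C)Cl
Why: Standard silylation of a secondary alcohol, needed so that the later enolate alkylation cannot O-allylate C3.

Step 6
Reactants: 6 tert-butyl{[(1R,2S,6S)-5,5-dimethoxy-6-methylbicyclo[4.1.0]heptan-2-yl]oxy}dimethylsilane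
Product: 7 (1S,5S,6R)-5-{[tert-butyl(dimethyl)silyl]oxy}-1-methylbicyclo[4.1.0]heptan-2-one
Conditions: PPTS (cat.), acetone/H2O 10:1, rt
Reagents that add atoms: water, O
Why: Mild acid-catalysed acetal hydrolysis of the dimethyl ketal, which a secondary TBS ether and the cyclopropane tolerate.

Step 7
Reactants: 7 (1S,5S,6R)-5-{[tert-butyl(dimethyl)silyl]oxy}-1-methylbicyclo[4.1.0]heptan-2-one
Product: 9 (2R,3R,4S)-4-{[tert-butyl(dimethyl)silyl]oxy}-2,3-dimethyl-2-(prop-2-en-1-yl)cyclohexan-1-one, via lithium enolate 8 (not isolated)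
Conditions: Li (2.2 equiv), NH3/THF, −78 °C; isoprene; allyl bromide (5 equiv), −78 → −33 °C; NH4Cl
Reagents that add atoms: allyl bromide, C=CCBr
Why: Stork-type dissolving-metal reductive alkylation, in which the exocyclic cyclopropane bond (best overlap with the carbonyl π system) is cleaved to give the C4 methyl and the tetrasubstituted enolate regiospecifically, and allyl bromide then enters anti to the adjacent pseudoaxial C4 methyl to set the C5 quaternary centre with the two methyls cis.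

Step 8
Reactants: 9 (2R,3R,4S)-4-{[tert-butyl(dimethyl)silyl]oxy}-2,3-dimethyl-2-(prop-2-en-1-yl)cyclohexan-1-one
Product: 10 (2R,3R,4S)-4-{[tert-butyl(dimethyl)silyl]oxy}-2,3-dimethyl-2-[(1E)-prop-1-en-1-yl]cyclohexan-1-one
Conditions: RuHCl(CO)(PPh3)3 (5 mol%), toluene, 80 °C
Reagents that add atoms: none
Why: Ruthenium-hydride alkene isomerisation moves the terminal double bond into the more stable internal (E)-propenyl position, a masked C6 aldehyde that cannot conjugate because the α-carbon is quaternary (any Z isomer gives the same aldehyde later).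

**Fragment B (C7–C9, C11–C13)**

Step 9
Reactants: 11 2-methylidenepropane-1,3-diol
Product: 12 2-({[tert-butyl(dimethyl)silyl]oxy}methyl)prop-2-en-1-ol
Conditions: NaH (1.0 equiv), THF, 0 °C → rt; TBSCl (1.0 equiv)
Reagents that add atoms: tert-butyldimethylsilyl chloride, CC(C)(C)[Si](C)(C)Cl
Why: Monosilylation of a symmetrical diol through its sparingly soluble monosodium alkoxide.

Step 10
Reactants: 12 2-({[tert-butyl(dimethyl)silyl]oxy}methyl)prop-2-en-1-ol
Product: 13 {[2-(bromomethyl)prop-2-en-1-yl]oxy}(tert-butyl)dimethylsilane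
Conditions: CBr4, PPh3, CH2Cl2, 0 °C
Reagents that add atoms: carbon tetrabromide, BrC(Br)(Br)Br
Why: Appel bromination of a primary allylic alcohol under neutral conditions.

Step 11
Reactants: 14 (4S)-4-benzyl-3-propanoyl-1,3-oxazolidin-2-one; 13 {[2-(bromomethyl)prop-2-en-1-yl]oxy}(tert-butyl)dimethylsilane
Product: 16 (4S)-4-benzyl-3-[(2R)-4-({[tert-butyl(dimethyl)silyl]oxy}methyl)-2-methylpent-4-enoyl]-1,3-oxazolidin-2-one, via sodium enolate 15 (not isolated)
Conditions: NaN(SiMe3)2, THF, −78 °C; then 13, −78 → −40 °C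
Reagents that add atoms: none
Why: Evans asymmetric alkylation, in which the chelated (Z)-sodium enolate is attacked by the allylic bromide on the face opposite the benzyl group to set C11 as (R).

Step 12
Reactants: 16 (4S)-4-benzyl-3-[(2R)-4-({[tert-butyl(dimethyl)silyl]oxy}methyl)-2-methylpent-4-enoyl]-1,3-oxazolidin-2-one
Product: 17 2-(trimethylsilyl)ethyl (2R)-4-({[tert-butyl(dimethyl)silyl]oxy}methyl)-2-methylpent-4-enoate
Conditions: Me3SiCH2CH2OH (3 equiv), n-BuLi (2 equiv), THF, −78 → 0 °C; aq. NH4Cl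
Reagents that add atoms: 2-(trimethylsilyl)ethanol, C[Si](C)(C)CCO
Why: Transesterification of the imide by a lithium alkoxide (exocyclic acyl cleavage) removes the auxiliary without epimerising the α-methyl centre and installs a fluoride-labile ester.

Step 13
Reactants: 17 2-(trimethylsilyl)ethyl (2R)-4-({[tert-butyl(dimethyl)silyl]oxy}methyl)-2-methylpent-4-enoate
Product: 18 2-(trimethylsilyl)ethyl (2R)-4-(bromomethyl)-2-methylpent-4-enoate
Conditions: Ph3PBr2 (1.3 equiv), CH2Cl2, 0 °C → rt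
Reagents that add atoms: dibromotriphenylphosphorane, BrP(Br)(c1ccccc1)(c1ccccc1)c1ccccc1
Why: Appel-type direct conversion of a primary silyl ether into the bromide, which avoids a free δ-hydroxy ester that could lactonise.

**Union and endgame**

Step 14
Reactants: 18 2-(trimethylsilyl)ethyl (2R)-4-(bromomethyl)-2-methylpent-4-enoate; 10 (2R,3R,4S)-4-{[tert-butyl(dimethyl)silyl]oxy}-2,3-dimethyl-2-[(1E)-prop-1-en-1-yl]cyclohexan-1-one
Product: 20 2-(trimethylsilyl)ethyl (2R)-4-{[(1S,2R,3R,4S)-4-{[tert-butyl(dimethyl)silyl]oxy}-1-hydroxy-2,3-dimethyl-2-[(1E)-prop-1-en-1-yl]cyclohexyl]methyl}-2-methylpent-4-enoate, via allylzinc bromide 19 (not isolated)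
Conditions: Zn dust, LiCl, THF, 0 °C; then 10, −78 °C → rt; aq. NH4Cl
Reagents that add atoms: none
Why: Carbonyl allylation with an ester-tolerant allylzinc whose two termini are equivalent adds irreversibly to the hindered ketone from the α face, away from the cis C4/C5 methyls (axial attack is blocked by the axial C4 methyl in the favoured chair), so C9 enters α and the new C10 hydroxyl is β, cis to the C5 methyl.

Step 15
Reactants: 20 2-(trimethylsilyl)ethyl (2R)-4-{[(1S,2R,3R,4S)-4-{[tert-butyl(dimethyl)silyl]oxy}-1-hydroxy-2,3-dimethyl-2-[(1E)-prop-1-en-1-yl]cyclohexyl]methyl}-2-methylpent-4-enoate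
Product: 21 2-(trimethylsilyl)ethyl (2R)-4-{[(1S,2R,3R,4S)-4-{[tert-butyl(dimethyl)silyl]oxy}-2,3-dimethyl-2-[(1E)-prop-1-en-1-yl]-1-[(triethylsilyl)oxy]cyclohexyl]methyl}-2-methylpent-4-enoate
Conditions: TESOTf, 2,6-lutidine, CH2Cl2, −78 → 0 °C; aq. NaHCO3
Reagents that add atoms: triethylsilyl trifluoromethanesulfonate, CC[Si](CC)(CC)OS(=O)(=O)C(F)(F)F
Why: Silyl triflate silylation of the tertiary alcohol blocks retro-aldol fragmentation of the β-hydroxy carbonyl compounds that follow.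

Step 16
Reactants: 21 2-(trimethylsilyl)ethyl (2R)-4-{[(1S,2R,3R,4S)-4-{[tert-butyl(dimethyl)silyl]oxy}-2,3-dimethyl-2-[(1E)-prop-1-en-1-yl]-1-[(triethylsilyl)oxy]cyclohexyl]methyl}-2-methylpent-4-enoate
Product: 23 2-(trimethylsilyl)ethyl (2R)-5-[(1S,2R,3R,4S)-4-{[tert-butyl(dimethyl)silyl]oxy}-2-formyl-2,3-dimethyl-1-[(triethylsilyl)oxy]cyclohexyl]-2-methyl-4-oxopentanoate, via bis-ozonide 22 (not isolated)
Conditions: O3, CH2Cl2, −78 °C; PPh3, −78 °C → rt
Reagents that add atoms: ozone, [O-][O+]=O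
Why: Ozonolysis with reductive work-up cleaves the 1,1-disubstituted alkene to the C8 ketone and the propenyl group to the C6 aldehyde in one operation, and silyl ethers and the ester are inert.

Step 17
Reactants: 23 2-(trimethylsilyl)ethyl (2R)-5-[(1S,2R,3R,4S)-4-{[tert-butyl(dimethyl)silyl]oxy}-2-formyl-2,3-dimethyl-1-[(triethylsilyl)oxy]cyclohexyl]-2-methyl-4-oxopentanoate
Product: 24 2-(trimethylsilyl)ethyl (3S,4R,5R,10S,11R)-3-{[tert-butyl(dimethyl)silyl]oxy}-8-oxo-10-[(triethylsilyl)oxy]eremophil-6-en-12-oate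
Conditions: piperidine (1 equiv), AcOH (1 equiv), toluene, 4 Å sieves, 60 °C
Reagents that add atoms: none
Why: Amine/acid-mediated intramolecular aldol condensation closes ring B, since only C7 can reach the non-enolisable C6 aldehyde through a six-membered ring (C9 would give a four-membered ring) and dehydration can only give the C6=C7 enone because C5 is quaternary.

Step 18
Reactants: 24 2-(trimethylsilyl)ethyl (3S,4R,5R,10S,11R)-3-{[tert-butyl(dimethyl)silyl]oxy}-8-oxo-10-[(triethylsilyl)oxy]eremophil-6-en-12-oate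
Product: 25 2-(trimethylsilyl)ethyl (3S,4R,5R,10S,11R)-3,10-dihydroxy-8-oxoeremophil-6-en-12-oate
Conditions: HF·pyridine, pyridine/THF, 0 °C → rt
Reagents that add atoms: none
Why: Buffered, non-basic fluoride desilylation removes both silyl ethers while the TMSE ester, which needs free fluoride ion, and the β-hydroxy enone survive.

Step 19
Reactants: 25 2-(trimethylsilyl)ethyl (3S,4R,5R,10S,11R)-3,10-dihydroxy-8-oxoeremophil-6-en-12-oate; 26 angelic acid [(2Z)-2-methylbut-2-enoic acid]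
Product: 28 2-(trimethylsilyl)ethyl (3S,4R,5R,10S,11R)-10-hydroxy-3-{[(2Z)-2-methylbut-2-enoyl]oxy}-8-oxoeremophil-6-en-12-oate, via mixed anhydride 27 (not isolated)
Conditions: 2,4,6-trichlorobenzoyl chloride, Et3N, toluene, rt; then 25, 75 °C (no DMAP)
Reagents that add atoms: none
Why: Yamaguchi-type mixed-anhydride esterification without a nucleophilic catalyst acylates only the secondary C3 hydroxyl (the tertiary C10 hydroxyl is inert) and avoids Z-to-E isomerisation of the angelate.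

Step 20
Reactants: 28 2-(trimethylsilyl)ethyl (3S,4R,5R,10S,11R)-10-hydroxy-3-{[(2Z)-2-methylbut-2-enoyl]oxy}-8-oxoeremophil-6-en-12-oate
Product: 29 (3S,4R,5R,10S,11R)-3-angeloyloxy-10-hydroxy-8-oxoeremophil-6-en-12-oic acid, i.e. (2R)-2-[(4aS,7S,8R,8aR)-4a-hydroxy-8,8a-dimethyl-7-{[(2Z)-2-methylbut-2-enoyl]oxy}-3-oxo-3,4,4a,5,6,7,8,8a-octahydronaphthalen-2-yl]propanoic acid (target)
Conditions: tris(dimethylamino)sulfonium difluorotrimethylsilicate (TASF), DMF, 0 °C → rt; cold 0.1 M HCl to pH 4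
Reagents that add atoms: none
Why: Fluoride-induced β-elimination (fragmentation) of the 2-(trimethylsilyl)ethyl ester frees the acid without hydroxide or strong acid, so the angelate, the tertiary β-hydroxy enone and the C11 centre are untouched.

## Compound list

1 | 4-methoxy-3-methylphenol | COc1ccc(O)cc1C | starting material
2 | 4,4-dimethoxy-3-methylcyclohexa-2,5-dien-1-one | COC1(OC)C=CC(=O)C=C1C | intermediate
3 | 4,4-dimethoxy-3-methylcyclohex-2-en-1-one | COC1(OC)CCC(=O)C=C1C | intermediate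
4 | (1S)-4,4-dimethoxy-3-methylcyclohex-2-en-1-ol | O[C@H]1CCC(OC)(OC)C(C)=C1 | intermediate
5 | (1R,2S,6S)-5,5-dimethoxy-6-methylbicyclo[4.1.0]heptan-2-ol (CH2 cis to OH) | O[C@H]1CCC(OC)(OC)[C@@]2(C)C[C@@H]12 | intermediate
6 | tert-butyl{[(1R,2S,6S)-5,5-dimethoxy-6-methylbicyclo[4.1.0]heptan-2-yl]oxy}dimethylsilane | CC(C)(C)[Si](C)(C)O[C@H]1CCC(OC)(OC)[C@@]2(C)C[C@@H]12 | intermediate
7 | (1S,5S,6R)-5-{[tert-butyl(dimethyl)silyl]oxy}-1-methylbicyclo[4.1.0]heptan-2-one | CC(C)(C)[Si](C)(C)O[C@H]1CCC(=O)[C@@]2(C)C[C@@H]12 | intermediate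
8 | lithium (3R,4S)-4-{[tert-butyl(dimethyl)silyl]oxy}-2,3-dimethylcyclohex-1-en-1-olate | CC(C)(C)[Si](C)(C)O[C@H]1CCC(O[Li])=C(C)[C@H]1C | intermediate
9 | (2R,3R,4S)-4-{[tert-butyl(dimethyl)silyl]oxy}-2,3-dimethyl-2-(prop-2-en-1-yl)cyclohexan-1-one | CC(C)(C)[Si](C)(C)O[C@H]1CCC(=O)[C@](C)(CC=C)[C@H]1C | intermediate
10 | (2R,3R,4S)-4-{[tert-butyl(dimethyl)silyl]oxy}-2,3-dimethyl-2-[(1E)-prop-1-en-1-yl]cyclohexan-1-one | CC(C)(C)[Si](C)(C)O[C@H]1CCC(=O)[C@](C)(/C=C/C)[C@H]1C | intermediate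
11 | 2-methylidenepropane-1,3-diol | C=C(CO)CO | starting material
12 | 2-({[tert-butyl(dimethyl)silyl]oxy}methyl)prop-2-en-1-ol | C=C(CO)CO[Si](C)(C)C(C)(C)C | intermediate
13 | {[2-(bromomethyl)prop-2-en-1-yl]oxy}(tert-butyl)dimethylsilane | C=C(CBr)CO[Si](C)(C)C(C)(C)C | intermediate
14 | (4S)-4-benzyl-3-propanoyl-1,3-oxazolidin-2-one | CCC(=O)N1[C@@H](Cc2ccccc2)COC1=O | starting material
15 | sodium (Z)-enolate of 14 | C/C=C(\O[Na])N1[C@@H](Cc2ccccc2)COC1=O | intermediate
16 | (4S)-4-benzyl-3-[(2R)-4-({[tert-butyl(dimethyl)silyl]oxy}methyl)-2-methylpent-4-enoyl]-1,3-oxazolidin-2-one | C[C@H](CC(=C)CO[Si](C)(C)C(C)(C)C)C(=O)N1[C@@H](Cc2ccccc2)COC1=O | intermediate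
17 | 2-(trimethylsilyl)ethyl (2R)-4-({[tert-butyl(dimethyl)silyl]oxy}methyl)-2-methylpent-4-enoate | C[C@H](CC(=C)CO[Si](C)(C)C(C)(C)C)C(=O)OCC[Si](C)(C)C | intermediate
18 | 2-(trimethylsilyl)ethyl (2R)-4-(bromomethyl)-2-methylpent-4-enoate | C[C@H](CC(=C)CBr)C(=O)OCC[Si](C)(C)C | intermediate
19 | {2-[(2R)-2-methyl-3-oxo-3-[2-(trimethylsilyl)ethoxy]propyl]prop-2-en-1-yl}zinc bromide | C[C@H](CC(=C)C[Zn]Br)C(=O)OCC[Si](C)(C)C | intermediate
20 | 2-(trimethylsilyl)ethyl (2R)-4-{[(1S,2R,3R,4S)-4-{[tert-butyl(dimethyl)silyl]oxy}-1-hydroxy-2,3-dimethyl-2-[(1E)-prop-1-en-1-yl]cyclohexyl]methyl}-2-methylpent-4-enoate | CC(C)(C)[Si](C)(C)O[C@H]1CC[C@](O)(CC(=C)C[C@@H](C)C(=O)OCC[Si](C)(C)C)[C@](C)(/C=C/C)[C@H]1C | intermediate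
21 | 1-O-triethylsilyl ether of 20 | CC(C)(C)[Si](C)(C)O[C@H]1CC[C@](O[Si](CC)(CC)CC)(CC(=C)C[C@@H](C)C(=O)OCC[Si](C)(C)C)[C@](C)(/C=C/C)[C@H]1C | intermediate
22 | bis(1,2,4-trioxolane) of 21 (mixture at the trioxolane carbons) | CC(C)(C)[Si](C)(C)O[C@H]1CC[C@](O[Si](CC)(CC)CC)(CC2(C[C@@H](C)C(=O)OCC[Si](C)(C)C)OCOO2)[C@](C)(C2OC(C)OO2)[C@H]1C | intermediate
23 | 2-(trimethylsilyl)ethyl (2R)-5-[(1S,2R,3R,4S)-4-{[tert-butyl(dimethyl)silyl]oxy}-2-formyl-2,3-dimethyl-1-[(triethylsilyl)oxy]cyclohexyl]-2-methyl-4-oxopentanoate | CC(C)(C)[Si](C)(C)O[C@H]1CC[C@](O[Si](CC)(CC)CC)(CC(=O)C[C@@H](C)C(=O)OCC[Si](C)(C)C)[C@](C)(C=O)[C@H]1C | intermediate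
24 | 2-(trimethylsilyl)ethyl (3S,4R,5R,10S,11R)-3-{[tert-butyl(dimethyl)silyl]oxy}-8-oxo-10-[(triethylsilyl)oxy]eremophil-6-en-12-oate (cis-fused) | CC(C)(C)[Si](C)(C)O[C@H]1CC[C@]2(O[Si](CC)(CC)CC)CC(=O)C([C@@H](C)C(=O)OCC[Si](C)(C)C)=C[C@]2(C)[C@H]1C | intermediate
25 | 2-(trimethylsilyl)ethyl (3S,4R,5R,10S,11R)-3,10-dihydroxy-8-oxoeremophil-6-en-12-oate | O[C@H]1CC[C@]2(O)CC(=O)C([C@@H](C)C(=O)OCC[Si](C)(C)C)=C[C@]2(C)[C@H]1C | intermediate
26 | angelic acid, (2Z)-2-methylbut-2-enoic acid | C/C=C(/C)C(=O)O | starting material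
27 | (2Z)-2-methylbut-2-enoic 2,4,6-trichlorobenzoic anhydride | C/C=C(/C)C(=O)OC(=O)c1c(Cl)cc(Cl)cc1Cl | intermediate
28 | 2-(trimethylsilyl)ethyl (3S,4R,5R,10S,11R)-10-hydroxy-3-{[(2Z)-2-methylbut-2-enoyl]oxy}-8-oxoeremophil-6-en-12-oate | C/C=C(/C)C(=O)O[C@H]1CC[C@]2(O)CC(=O)C([C@@H](C)C(=O)OCC[Si](C)(C)C)=C[C@]2(C)[C@H]1C | intermediate
29 | (2R)-2-[(4aS,7S,8R,8aR)-4a-hydroxy-8,8a-dimethyl-7-{[(2Z)-2-methylbut-2-enoyl]oxy}-3-oxo-3,4,4a,5,6,7,8,8a-octahydronaphthalen-2-yl]propanoic acid | C/C=C(/C)C(=O)O[C@H]1CC[C@]2(O)CC(=O)C([C@@H](C)C(=O)O)=C[C@]2(C)[C@H]1C | target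

## Step count and risks

Total: 20 steps. Longest linear sequence: 15 steps (steps 1–8, then 14–20); fragment B is 5 steps (9–13).

**Step 14 (allylzinc addition).** The ketone is flanked by a quaternary carbon, and the C10 configuration rests on a facial preference argued from conformational analysis, not on a precedent for this exact ketone. Fallback, setting out from 10 and 18 and coming back at 25: if the addition gives mainly the other face, the material is not discarded. The resulting 2-(trimethylsilyl)ethyl (2R)-4-{[(1R,2R,3R,4S)-4-{[tert-butyl(dimethyl)silyl]oxy}-1-hydroxy-2,3-dimethyl-2-[(1E)-prop-1-en-1-yl]cyclohexyl]methyl}-2-methylpent-4-enoate F1 is taken through the operations of steps 15–18 as its triethylsilyl ether F2, the bis-ozonide F3, the 10-epi keto aldehyde F4, the trans-fused silylated enone F5 and the trans-fused diol ester F6. Because the C9–C10 bond of F6 is a ring aldol bond, F6 is then equilibrated by retro-aldol/aldol (KOtBu 0.2 equiv, THF/t-BuOH, −20 → 0 °C), so that C10 is set under thermodynamic ring-closure control, which is expected to favour the cis-fused ketol 25, as in Robinson-annulation ketols.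

**Step 17 (ring B cyclodehydration).** The C6 aldehyde is neopentyl and very hindered, and the β-silyloxy ketone could instead lose the C10 oxygen. Fallback, setting out from 23 and coming back at 24: replace the reversible amine-catalysed condensation by a directed, stoichiometric aldol addition followed by a separate dehydration. Dicyclohexylboron chloride/Et3N (Et2O, −78 → 0 °C) enolises the C8 ketone kinetically at the less hindered C7 side, and the boron enolate closes onto the aldehyde to give the 6-hydroxy-8-oxo-eremophilane ketol F7 (mixture at C6/C7). Burgess reagent (toluene, 50 °C) then removes the secondary C6 hydroxyl, which can only eliminate toward C7, giving 24.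

**Step 19 (angeloylation).** The 3β-hydroxyl is axial and flanked by the C4 methyl, and angelates isomerise readily to tiglates under forcing acylation. Fallback, setting out from 25 and coming back at 28: build the Z-alkene on the substrate instead of transferring it. 25 is esterified (DCC, cat. DMAP, CH2Cl2, 0 °C) with 2-[bis(2,2,2-trifluoroethoxy)phosphoryl]propanoic acid to the C3 phosphonopropanoate F8. A Still–Gennari olefination of F8 (KN(SiMe3)2 1.0 equiv, 18-crown-6, THF, −78 °C, then acetaldehyde) then gives the (Z)-2-methylbut-2-enoate 28.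

## Further compounds

F1 | step 14 | 2-(trimethylsilyl)ethyl (2R)-4-{[(1R,2R,3R,4S)-4-{[tert-butyl(dimethyl)silyl]oxy}-1-hydroxy-2,3-dimethyl-2-[(1E)-prop-1-en-1-yl]cyclohexyl]methyl}-2-methylpent-4-enoate (C10 epimer of 20) | CC(C)(C)[Si](C)(C)O[C@H]1CC[C@@](O)(CC(=C)C[C@@H](C)C(=O)OCC[Si](C)(C)C)[C@](C)(/C=C/C)[C@H]1C
F2 | step 14 | 1-O-triethylsilyl ether of F1 (C10 epimer of 21) | CC(C)(C)[Si](C)(C)O[C@H]1CC[C@@](O[Si](CC)(CC)CC)(CC(=C)C[C@@H](C)C(=O)OCC[Si](C)(C)C)[C@](C)(/C=C/C)[C@H]1C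
F3 | step 14 | bis(1,2,4-trioxolane) of F2 (C10 epimer of 22) | CC(C)(C)[Si](C)(C)O[C@H]1CC[C@@](O[Si](CC)(CC)CC)(CC2(C[C@@H](C)C(=O)OCC[Si](C)(C)C)OCOO2)[C@](C)(C2OC(C)OO2)[C@H]1C
F4 | step 14 | 2-(trimethylsilyl)ethyl (2R)-5-[(1R,2R,3R,4S)-4-{[tert-butyl(dimethyl)silyl]oxy}-2-formyl-2,3-dimethyl-1-[(triethylsilyl)oxy]cyclohexyl]-2-methyl-4-oxopentanoate (C10 epimer of 23) | CC(C)(C)[Si](C)(C)O[C@H]1CC[C@@](O[Si](CC)(CC)CC)(CC(=O)C[C@@H](C)C(=O)OCC[Si](C)(C)C)[C@](C)(C=O)[C@H]1C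
F5 | step 14 | 2-(trimethylsilyl)ethyl (3S,4R,5R,10R,11R)-3-{[tert-butyl(dimethyl)silyl]oxy}-8-oxo-10-[(triethylsilyl)oxy]eremophil-6-en-12-oate (trans-fused) | CC(C)(C)[Si](C)(C)O[C@H]1CC[C@@]2(O[Si](CC)(CC)CC)CC(=O)C([C@@H](C)C(=O)OCC[Si](C)(C)C)=C[C@]2(C)[C@H]1C
F6 | step 14 | 2-(trimethylsilyl)ethyl (3S,4R,5R,10R,11R)-3,10-dihydroxy-8-oxoeremophil-6-en-12-oate (trans-fused) | O[C@H]1CC[C@@]2(O)CC(=O)C([C@@H](C)C(=O)OCC[Si](C)(C)C)=C[C@]2(C)[C@H]1C
F7 | step 17 | 2-(trimethylsilyl)ethyl (3S,4R,5S,10S,11R)-3-{[tert-butyl(dimethyl)silyl]oxy}-6-hydroxy-8-oxo-10-[(triethylsilyl)oxy]eremophilan-12-oate (mixture at C6 and C7) | CC(C)(C)[Si](C)(C)O[C@H]1CC[C@]2(O[Si](CC)(CC)CC)CC(=O)C([C@@H](C)C(=O)OCC[Si](C)(C)C)C(O)[C@]2(C)[C@H]1C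
F8 | step 19 | 2-(trimethylsilyl)ethyl (3S,4R,5R,10S,11R)-3-({2-[bis(2,2,2-trifluoroethoxy)phosphoryl]propanoyl}oxy)-10-hydroxy-8-oxoeremophil-6-en-12-oate (mixture at the phosphonate α-carbon) | CC(C(=O)O[C@H]1CC[C@]2(O)CC(=O)C([C@@H](C)C(=O)OCC[Si](C)(C)C)=C[C@]2(C)[C@H]1C)P(=O)(OCC(F)(F)F)OCC(F)(F)F
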